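The earlier runs and the new flask are simulated on assumed constants; scatter was added.

**One-step world.** Picture each substrate going in a single step with the reagent on the free catalyst. Both then meet the same reagent and catalyst at every moment, so they run on one clock, and the logarithm of the fraction left of the left-handed substrate stays a fixed multiple of that of the right-handed one.

common to all: left-handed substrate 43 mM; right-handed substrate 43 mM; free catalyst 22 µM
- north-east: reagent 47 mM; run made earlier
- south-west: reagent 49 mM; run made earlier
- south: reagent 58 mM; run made earlier
- Monday's: reagent 64.5 mM; time 2.0 min
- Tuesday's: reagent 40.0 mM; time 2.0 min

| run | time / s | right-handed substrate / % | left-handed substrate / % |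
|---|---|---|---|
| north-east | 10.0 | 50 | 44 |
| north-east | 30.0 | 45 | 40 |
| north-east | 60.0 | 43 | 32 |
| north-east | 80.0 | 40 | 31 |
| north-east | 120 | 38 | 30 |
| south-west | 10.0 | 46 | 43 |
| south-west | 20.0 | 46 | 39 |
| south-west | 30.0 | 44 | 37 |
| south-west | 60.0 | 42 | 35 |
| south-west | 120 | 37 | 28 |
| south | 25.0 | 42 | 37 |
| south | 50.0 | 40 | 33 |
| south | 80.0 | 39 | 29 |
| south | 90.0 | 39 | 26 |
| south | 120 | 36 | 26 |

(scatter of a reading: 1.5 percentage points)

- free catalyst is single-handed; left-handed substrate and right-handed substrate are mirror images of each other, charged as a racemate, each of them at the stated concentration
- the earlier runs were read with a standard deviation of 1.5 percentage points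
- an excess is the difference of the two amounts in percent of their sum
- an excess is below zero if the other one leads

* which of the two ends with the higher excess of right-handed substrate over left-handed substrate among what is left of the two ("neither" if they lie within 2 percentage points) (Monday's / Tuesday's / neither)
* excess of right-handed substrate over left-handed substrate among what is left of the two at the end, Monday's
* excess of right-handed substrate over left-handed substrate among what is left of the two at the end, Tuesday's

**In the flask.** For whoever takes over: a reading counts both substrates in its charge, so doubling it gives the fraction of a substrate's own charge. The south run lost more left-handed substrate by its last reading than the other runs. At 120 s it kept 72.0% of the right-handed and 52.0% of the left-handed. The ratio of their logarithms, the selectivity factor, reads 1.99, with the scatter of those readings.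

**When you come.** The reagent falls during a run. We replace its curve by its mean and assume that mean is the same fraction of the charge in each flask, an assumption, as the readings do not show the reagent. Monday's and Tuesday's have the free catalyst charge and the time of the south run's last reading, so the clock then runs in proportion to the reagent charged, and the south fraction is raised to the ratio of charges. By our reckoning, at 2.0 min Monday's keeps 69.4% of the right-handed substrate, for an excess of 17.9%. Tuesday's keeps 79.7%, for 11.2%.

**Leave the timer.** With the factor held, the excess rises as the right-handed fraction falls, so a flask stopped early reads low.

**The forecast.** It says Monday's, with 18.5% and 11.5%, a little above ours, and holds that “the excess depends mainly on conversion”.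

**The result.** Monday's ends higher, at 18.8% against 11.8%.

    reagent + free catalyst + left-handed substrate → free catalyst + left-handed product (k = 12000 M⁻² s⁻¹)
    reagent + free catalyst + right-handed substrate → free catalyst + right-handed product (k = 5800 M⁻² s⁻¹)
    left-handed product ⇌ right-handed product (k = 0.0240 s⁻¹)
    2 free catalyst → spent catalyst (k = 240 M⁻¹ s⁻¹)
    2 reagent → self-condensation product (k = 0.0310 M⁻¹ s⁻¹)

**Same factor.** Monday's keeps 70% of the right-handed substrate; raised to our factor, that gives 49.2% of the left-handed, and the flask holds 48%. A neighbour of Monday's, charged with 0.088 mM of free catalyst, keeps less right-handed substrate, 56%. The same reckoning gives 31.2% of the left-handed and an excess of 28.4%. That neighbour holds 30% and ends at an excess of 30.3%.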